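**Retrosynthetic overview**

1. Target ⇐ oxidation of a C5 alcohol ⇐ hydroxyl-directed epoxidation of C3=C4 ⇐ 1,2-reduction of an α′,γ-diacetoxy enone that already carries the C8 angelate. Direct Weitz–Scheffer epoxidation of the enone is avoided because, as with carvone, it should place the epoxide trans to the C1 side chain. The epoxide is the only ring made (last step but one); the six-membered ring is that of carvone.
2. C8 angelate ⇐ Yamaguchi esterification; C6–OAc ⇐ enolate hydroxylation; C2–OAc ⇐ vinylogous Rubottom oxidation of the extended silyl dienol ether (both anti to the C1 side chain).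
3. Prenyl terminus CH=C(CH3)2 ⇐ Ni-catalysed methylation of a (Z)-enol carbamate CH=C(CH3)OCb.
4. Key C8–C9 bond ⇐ homoaldol reaction: the CH2 terminus of a chiral titanated but-3-en-2-yl carbamate (a homoenolate, nucleophilic β-carbon of a masked ketone) attacks the aldehyde carbon of a carvone-derived 2-substituted acrolein and fixes (8S) by 1,3-chirality transfer.
5. Enal ⇐ (R)-carvone by allylic chlorination and N-oxide oxidation.

Assumption: Li→Ti exchange with Ti(OiPr)4 on the lithiated secondary allyl carbamate is invertive and the aldehyde addition is suprafacial through a chair (carbamoyloxy axial), as established for related carbamates; the route is written for the carbamate enantiomer that gives (8S).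

Numbering used in names and comments: ring C1 (bears the side chain), C2, C3, C4 (bears CH3), C5 (C=O), C6; side chain C7(=C14H2)–C8–C9–C10=C11(CH3)2; Cb = C(O)N(iPr)2; TBS = tert-butyldimethylsilyl.

**Route**

Step 1
Reactants: 1 (R)-(−)-carvone
Product: 2 (5R)-5-(3-chloroprop-1-en-2-yl)-2-methylcyclohex-2-en-1-one
Conditions: Ca(OCl)2, CO2 (dry ice), CH2Cl2–H2O, 0 °C
Reagents that add atoms: calcium hypochlorite, [Ca+2].[O-]Cl.[O-]Cl
Why: Ene-type allylic chlorination by HOCl of the electron-rich 1,1-disubstituted alkene with double-bond shift (known for carvone); the conjugated ring alkene is deactivated and the stereocentre is untouched.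

Step 2
Reactants: 2 (5R)-5-(3-chloroprop-1-en-2-yl)-2-methylcyclohex-2-en-1-one
Product: 4 2-[(1R)-4-methyl-5-oxocyclohex-3-en-1-yl]prop-2-enal, via alkoxymorpholinium chloride 3 (not isolated)
Conditions: NMO (4 equiv), KI (10 mol %), 4 Å MS, MeCN, rt
Reagents that add atoms: N-methylmorpholine N-oxide, C[N+]1([O-])CCOCC1
Why: Kornblum-type N-oxide oxidation of an allylic halide (O-alkylation, then elimination of N-methylmorpholine); the allyl unit is symmetric, so SN2 and SN2′ attack give the same enal.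

Step 3
Reactants: 5 but-3-en-2-ol; 6 N,N-diisopropylcarbamoyl chloride
Product: 7 but-3-en-2-yl N,N-diisopropylcarbamate
Conditions: pyridine, 90 °C
Reagents that add atoms: none
Why: O-carbamoylation; the C–O bond of the stereocentre is not broken, so configuration is retained.

Step 4
Reactants: 7 but-3-en-2-yl N,N-diisopropylcarbamate of the handedness that gives 10; 4 2-[(1R)-4-methyl-5-oxocyclohex-3-en-1-yl]prop-2-enal
Product: 10 (2Z,5S)-5-hydroxy-6-[(1R)-4-methyl-5-oxocyclohex-3-en-1-yl]hepta-2,6-dien-2-yl N,N-diisopropylcarbamate, via lithiated carbamate 8 (not isolated), via allyltitanate 9 (not isolated)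
Conditions: n-BuLi, TMEDA, Et2O–hexane, −78 °C; Ti(OiPr)4, −78 °C; then 4, −78 → −40 °C; H2O work-up
Reagents that add atoms: n-butyllithium, [Li]CCCC (Li held in 8 and 9 only); titanium tetraisopropoxide, CC(C)O[Ti](OC(C)C)(OC(C)C)OC(C)C (held in 9 only)
Why: Hoppe homoaldol reaction: retentive lithiation and invertive Li→Ti exchange give the configurationally stable allyltitanate, whose CH2 terminus (the homoenolate carbon, future C9) adds to the aldehyde only (the enone ketone is left) through a chair transition state with OCb axial and the aldehyde residue equatorial, giving (8S) and the (Z)-enol carbamate.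

Step 5
Reactants: 10 (2Z,5S)-5-hydroxy-6-[(1R)-4-methyl-5-oxocyclohex-3-en-1-yl]hepta-2,6-dien-2-yl N,N-diisopropylcarbamate
Product: 12 (2Z,5S)-5-(TBSO)-6-[(1S)-5-(TBSO)-4-methylcyclohexa-2,4-dien-1-yl]hepta-2,6-dien-2-yl N,N-diisopropylcarbamate, via dipotassium alkoxide dienolate 11 (not isolated)
Conditions: KOt-Bu (2.3 equiv), THF, −20 °C; then TBSCl (2.6 equiv), −20 °C → rt
Reagents that add atoms: potassium tert-butoxide, CC(C)(C)[O-].[K+] (K held in 11 only); tert-butyldimethylsilyl chloride, CC(C)(C)[Si](C)(C)Cl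
Why: Thermodynamic γ-deprotonation to the extended dienolate (as in α-alkylations of carvone) and O-silylation of both oxyanions; this masks the ketone as the through-conjugated silyl dienol ether needed in steps 6 and 7 and touches no stereocentre.

Step 6
Reactants: 12 (2Z,5S)-5-(TBSO)-6-[(1S)-5-(TBSO)-4-methylcyclohexa-2,4-dien-1-yl]hepta-2,6-dien-2-yl N,N-diisopropylcarbamate
Product: 13 tert-butyl{[(3S)-2-[(1S)-5-(TBSO)-4-methylcyclohexa-2,4-dien-1-yl]-6-methylhepta-1,5-dien-3-yl]oxy}dimethylsilane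
Conditions: MeMgBr (4 equiv), Ni(acac)2 (10 mol %), Et2O–toluene, 0 °C → rt
Reagents that add atoms: methylmagnesium bromide, C[Mg]Br
Why: Ni-catalysed Kumada-type cross-coupling of the enol carbamate C–O bond (oxidative addition to zerovalent nickel, transmetalation, reductive elimination) replaces OCb by CH3 to give the prenyl terminus; no ketone or ester is present and the hindered tetrasubstituted TBS dienol ether is far less prone to C–O insertion.

Step 7
Reactants: 13 tert-butyl{[(3S)-2-[(1S)-5-(TBSO)-4-methylcyclohexa-2,4-dien-1-yl]-6-methylhepta-1,5-dien-3-yl]oxy}dimethylsilane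
Product: 15 (8S)-8-(TBSO)-2-hydroxybisabola-3,7(14),10-trien-5-one with 2-OH trans to the C1 side chain, via vinyl epoxide 14 (not isolated)
Conditions: dimethyldioxirane (1.05 equiv), acetone–CH2Cl2, −78 °C; aq NaHCO3 work-up
Reagents that add atoms: dimethyldioxirane, CC1(C)OO1
Why: Vinylogous Rubottom oxidation: the electrophilic oxidant attacks the terminal C2=C3 bond of the 1-silyloxy diene (largest HOMO coefficient, as in 6-hydroxylation of steroidal 3,5-dienol ethers) much faster than the prenyl or 1,1-disubstituted alkenes and anti to the adjacent C1 side chain; the epoxide opens to the trans-γ-hydroxy enone, setting C2.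

Step 8
Reactants: 15 (8S)-8-(TBSO)-2-hydroxybisabola-3,7(14),10-trien-5-one
Product: 18 (8S)-8-(TBSO)-2,6-diacetoxybisabola-3,7(14),10-trien-5-one with both acetoxy groups trans to the C1 side chain, via dipotassium enolate 16 (not isolated), via dipotassium dialkoxide 17 (not isolated)
Conditions: KN(SiMe3)2 (2.2 equiv), THF, −78 °C; 3-phenyl-2-(phenylsulfonyl)oxaziridine (1.3 equiv), −78 °C; then Ac2O, DMAP, −78 → 0 °C
Reagents that add atoms: potassium bis(trimethylsilyl)amide, C[Si](C)(C)[N-][Si](C)(C)C.[K+] (K held in 16 and 17 only); 3-phenyl-2-(phenylsulfonyl)oxaziridine, O=S(=O)(c1ccccc1)N1OC1c1ccccc1; acetic anhydride, CC(=O)OC(C)=O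
Why: Kinetic α′-enolisation of the alkoxide–enone, Davis oxaziridine hydroxylation of the C6 enolate anti to the adjacent C1 side chain (sets C6), and in situ acetylation of both potassium alkoxides.

Step 9
Reactants: 18 (8S)-8-(TBSO)-2,6-diacetoxybisabola-3,7(14),10-trien-5-one
Product: 19 (8S)-2,6-diacetoxy-8-hydroxybisabola-3,7(14),10-trien-5-one
Conditions: HF·pyridine, pyridine–THF, 0 °C → rt
Reagents that add atoms: none
Why: Fluoride-driven cleavage of the secondary silyl ether under buffered conditions that leave the acetates and the enone untouched; no stereocentre is affected.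

Step 10
Reactants: 19 (8S)-2,6-diacetoxy-8-hydroxybisabola-3,7(14),10-trien-5-one; 20 angelic acid
Product: 22 (8S)-2,6-diacetoxy-8-angeloyloxybisabola-3,7(14),10-trien-5-one, via mixed anhydride 21 (not isolated)
Conditions: 20, 2,4,6-trichlorobenzoyl chloride, Et3N, toluene, rt; then 19, 80 °C
Reagents that add atoms: 2,4,6-trichlorobenzoyl chloride, O=C(Cl)c1c(Cl)cc(Cl)cc1Cl (held in 21 only)
Why: Yamaguchi esterification through the mixed anhydride without DMAP, conditions known to angeloylate hindered secondary alcohols without Z→E isomerisation; C8 keeps its configuration.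

Step 11
Reactants: 22 (8S)-2,6-diacetoxy-8-angeloyloxybisabola-3,7(14),10-trien-5-one
Product: 23 (8S)-2,6-diacetoxy-8-angeloyloxybisabola-3,7(14),10-trien-5-ol with 5-OH cis to the C1 side chain
Conditions: NaBH4, CeCl3·7H2O, MeOH, −78 °C
Reagents that add atoms: none
Why: Luche 1,2-reduction; axial hydride attack on the half-chair with all three ring substituents equatorial gives the equatorial C5 alcohol, cis to the C1 side chain and trans to C6–OAc (as carvone → cis-carveol), while the esters survive.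

Step 12
Reactants: 23 (8S)-2,6-diacetoxy-8-angeloyloxybisabola-3,7(14),10-trien-5-ol
Product: 24 (8S)-2,6-diacetoxy-8-angeloyloxy-3,4-epoxybisabola-7(14),10-dien-5-ol with the epoxide cis to 5-OH and to the C1 side chain
Conditions: VO(acac)2 (5 mol %), t-BuOOH, CH2Cl2, 0 °C → rt
Reagents that add atoms: tert-butyl hydroperoxide, CC(C)(C)OO
Why: Hydroxyl-directed vanadium-catalysed epoxidation delivers oxygen to C3=C4 syn to the C5 hydroxyl, which is also anti to C2–OAc, setting C3 and C4; alkenes without an allylic OH (prenyl, C7=C14, angelate) do not react.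

Step 13
Reactants: 24 (8S)-2,6-diacetoxy-8-angeloyloxy-3,4-epoxybisabola-7(14),10-dien-5-ol
Product: 25 target, (1R,2R,3S,4S,6S,8S)-2,6-diacetoxy-8-angeloyloxy-3,4-epoxybisabola-7(14),10-dien-5-one
Conditions: Dess–Martin periodinane, CH2Cl2, 0 °C → rt
Reagents that add atoms: none
Why: Dess–Martin oxidation of the secondary alcohol to the α,β-epoxy ketone under non-basic conditions that do not epimerise C6 or isomerise the angelate; the temporary C5 stereocentre is removed.

**Compound list**

1 | (R)-(−)-carvone, (5R)-2-methyl-5-(prop-1-en-2-yl)cyclohex-2-en-1-one | C=C([C@@H]1CC=C(C)C(=O)C1)C | starting material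
2 | (5R)-5-(3-chloroprop-1-en-2-yl)-2-methylcyclohex-2-en-1-one | C=C([C@@H]1CC=C(C)C(=O)C1)CCl | intermediate
3 | 4-methyl-4-({2-[(1R)-4-methyl-5-oxocyclohex-3-en-1-yl]prop-2-en-1-yl}oxy)morpholin-4-ium chloride | C=C([C@@H]1CC=C(C)C(=O)C1)CO[N+]1(C)CCOCC1.[Cl-] | intermediate (not isolated)
4 | 2-[(1R)-4-methyl-5-oxocyclohex-3-en-1-yl]prop-2-enal | C=C([C@@H]1CC=C(C)C(=O)C1)C=O | intermediate
5 | but-3-en-2-ol (one enantiomer, left unspecified in the SMILES of 5 and 7–9) | CC(O)C=C | starting material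
6 | N,N-diisopropylcarbamoyl chloride | CC(C)N(C(C)C)C(Cl)=O | starting material
7 | but-3-en-2-yl N,N-diisopropylcarbamate | CC(OC(=O)N(C(C)C)C(C)C)C=C | intermediate
8 | 2-lithiobut-3-en-2-yl N,N-diisopropylcarbamate (TMEDA complex) | CC([Li])(OC(=O)N(C(C)C)C(C)C)C=C | intermediate (not isolated)
9 | lithium [2-(N,N-diisopropylcarbamoyloxy)but-3-en-2-yl]tetraisopropoxytitanate | CC([Ti-](OC(C)C)(OC(C)C)(OC(C)C)OC(C)C)(OC(=O)N(C(C)C)C(C)C)C=C.[Li+] | intermediate (not isolated)
10 | (2Z,5S)-5-hydroxy-6-[(1R)-4-methyl-5-oxocyclohex-3-en-1-yl]hepta-2,6-dien-2-yl N,N-diisopropylcarbamate | C=C([C@@H]1CC=C(C)C(=O)C1)[C@H](C/C=C(/C)OC(=O)N(C(C)C)C(C)C)O | intermediate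
11 | dipotassium salt of 10: C8 alkoxide plus extended ring dienolate (O–C5=C4–C3=C2) | C=C([C@@H]1C=CC(C)=C([O-])C1)[C@H](C/C=C(/C)OC(=O)N(C(C)C)C(C)C)[O-].[K+].[K+] | intermediate (not isolated)
12 | (2Z,5S)-5-(TBSO)-6-[(1S)-5-(TBSO)-4-methylcyclohexa-2,4-dien-1-yl]hepta-2,6-dien-2-yl N,N-diisopropylcarbamate | C=C([C@@H]1C=CC(C)=C(O[Si](C)(C)C(C)(C)C)C1)[C@H](C/C=C(/C)OC(=O)N(C(C)C)C(C)C)O[Si](C)(C)C(C)(C)C | intermediate
13 | tert-butyl{[(3S)-2-[(1S)-5-(TBSO)-4-methylcyclohexa-2,4-dien-1-yl]-6-methylhepta-1,5-dien-3-yl]oxy}dimethylsilane | C=C([C@@H]1C=CC(C)=C(O[Si](C)(C)C(C)(C)C)C1)[C@H](CC=C(C)C)O[Si](C)(C)C(C)(C)C | intermediate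
14 | C2–C3 epoxide of 13 on the ring face opposite the C1 side chain (silyloxy vinyl epoxide) | C=C([C@@H]1[C@H]2O[C@H]2C(C)=C(O[Si](C)(C)C(C)(C)C)C1)[C@H](CC=C(C)C)O[Si](C)(C)C(C)(C)C | intermediate (not isolated)
15 | (8S)-8-(TBSO)-2-hydroxybisabola-3,7(14),10-trien-5-one, 2-OH trans to the C1 side chain, C1 as in carvone | C=C([C@@H]1[C@@H](O)C=C(C)C(=O)C1)[C@H](CC=C(C)C)O[Si](C)(C)C(C)(C)C | intermediate
16 | dipotassium salt of 15: C2 alkoxide plus C5=C6 enolate | C=C([C@@H]1[C@@H]([O-])C=C(C)C([O-])=C1)[C@H](CC=C(C)C)O[Si](C)(C)C(C)(C)C.[K+].[K+] | intermediate (not isolated)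
17 | dipotassium 2,6-dialkoxide of (8S)-8-(TBSO)-2,6-dihydroxybisabola-3,7(14),10-trien-5-one, both O trans to the C1 side chain | C=C([C@@H]1[C@@H]([O-])C=C(C)C(=O)[C@H]1[O-])[C@H](CC=C(C)C)O[Si](C)(C)C(C)(C)C.[K+].[K+] | intermediate (not isolated)
18 | (8S)-8-(TBSO)-2,6-diacetoxybisabola-3,7(14),10-trien-5-one, both OAc trans to the C1 side chain | C=C([C@@H]1[C@@H](OC(C)=O)C=C(C)C(=O)[C@H]1OC(C)=O)[C@H](CC=C(C)C)O[Si](C)(C)C(C)(C)C | intermediate
19 | (8S)-2,6-diacetoxy-8-hydroxybisabola-3,7(14),10-trien-5-one | C=C([C@@H]1[C@@H](OC(C)=O)C=C(C)C(=O)[C@H]1OC(C)=O)[C@H](CC=C(C)C)O | intermediate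
20 | angelic acid, (Z)-2-methylbut-2-enoic acid | C/C=C(/C)C(=O)O | starting material
21 | angelic 2,4,6-trichlorobenzoic anhydride | C/C=C(/C)C(=O)OC(=O)c1c(Cl)cc(Cl)cc1Cl | intermediate (not isolated)
22 | (8S)-2,6-diacetoxy-8-angeloyloxybisabola-3,7(14),10-trien-5-one | C=C([C@@H]1[C@@H](OC(C)=O)C=C(C)C(=O)[C@H]1OC(C)=O)[C@H](CC=C(C)C)OC(=O)/C(C)=C\C | intermediate
23 | (8S)-2,6-diacetoxy-8-angeloyloxybisabola-3,7(14),10-trien-5-ol, 5-OH cis to the C1 side chain | C=C([C@@H]1[C@@H](OC(C)=O)C=C(C)[C@H](O)[C@H]1OC(C)=O)[C@H](CC=C(C)C)OC(=O)/C(C)=C\C | intermediate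
24 | (8S)-2,6-diacetoxy-8-angeloyloxy-3,4-epoxybisabola-7(14),10-dien-5-ol, epoxide and 5-OH cis to the C1 side chain | C=C([C@@H]1[C@@H](OC(C)=O)[C@@H]2O[C@]2(C)[C@H](O)[C@H]1OC(C)=O)[C@H](CC=C(C)C)OC(=O)/C(C)=C\C | intermediate
25 | (1R,2R,3S,4S,6S,8S)-2,6-diacetoxy-8-angeloyloxy-3,4-epoxybisabola-7(14),10-dien-5-one (CNP0298051.3) | C=C([C@@H]1[C@@H](OC(C)=O)[C@@H]2O[C@]2(C)C(=O)[C@H]1OC(C)=O)[C@H](CC=C(C)C)OC(=O)/C(C)=C\C | target

**Step count and risks**

Total: 13 steps. Longest linear sequence: 12 steps from (R)-carvone (steps 1, 2, 4–13); step 3 is a one-step side branch.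

Steps most likely to fail:

Step 4 (homoaldol). The risk is the degree of chirality transfer with a γ-unsubstituted 1-methylallyl titanate and an α-branched enal. The fallback sets out from 4 and 7 and returns at 10. If the addition gives much of the C8 epimer, (2Z,5R)-5-hydroxy-6-[(1R)-4-methyl-5-oxocyclohex-3-en-1-yl]hepta-2,6-dien-2-yl N,N-diisopropylcarbamate F1, its stereocentre is corrected by substitution instead of reagent control. Mitsunobu reaction (4-nitrobenzoic acid, PPh3, DIAD, THF, 0 °C) inverts C8 to the (5S)-4-nitrobenzoate F2, and K2CO3 in MeOH releases 10.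

Step 6 (Ni-catalysed methylation). The risk is competing C–O insertion into, or isomerisation and aromatisation of, the silyl dienol ether. The fallback sets out from 10 and returns at 13 with the order of masking and coupling reversed. The ketone of 10 is protected in the flask as its lithium enolate (LiN(SiMe3)2, 2.2 equiv, THF, −78 °C), then Ni(acac)2 and MeMgBr are added. Aqueous quench gives (5R)-5-[(3S)-3-hydroxy-6-methylhepta-1,5-dien-2-yl]-2-methylcyclohex-2-en-1-one F3, which is bis-silylated under the conditions of step 5 to give 13.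

Step 7 (γ-oxidation). The risks are attack at the tetrasubstituted enol bond (α-hydroxylation) and partial epoxidation of the prenyl group. The fallback sets out from 13 and returns at 15 and uses a pericyclic oxidant that can only deliver oxygen to the diene termini. Singlet oxygen (O2, tetraphenylporphyrin, hν, CH2Cl2–MeOH, −78 °C, stopped at one equivalent) adds [4+2] across C2/C5 anti to the C1 side chain. The silylperoxy ketal collapses to the trans-γ-hydroperoxy enone, (8S)-8-(TBSO)-2-hydroperoxybisabola-3,7(14),10-trien-5-one F4, and PPh3 reduces it to 15.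

**Further compounds**

F1 | step 4 | (2Z,5R)-5-hydroxy-6-[(1R)-4-methyl-5-oxocyclohex-3-en-1-yl]hepta-2,6-dien-2-yl N,N-diisopropylcarbamate | C=C([C@@H]1CC=C(C)C(=O)C1)[C@@H](C/C=C(/C)OC(=O)N(C(C)C)C(C)C)O
F2 | step 4 | (2Z,5S)-2-(N,N-diisopropylcarbamoyloxy)-6-[(1R)-4-methyl-5-oxocyclohex-3-en-1-yl]hepta-2,6-dien-5-yl 4-nitrobenzoate | C=C([C@@H]1CC=C(C)C(=O)C1)[C@H](C/C=C(/C)OC(=O)N(C(C)C)C(C)C)OC(=O)c1ccc(cc1)[N+](=O)[O-]
F3 | step 6 | (5R)-5-[(3S)-3-hydroxy-6-methylhepta-1,5-dien-2-yl]-2-methylcyclohex-2-en-1-one | C=C([C@@H]1CC=C(C)C(=O)C1)[C@H](CC=C(C)C)O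
F4 | step 7 | (8S)-8-(TBSO)-2-hydroperoxybisabola-3,7(14),10-trien-5-one, 2-OOH trans to the C1 side chain | C=C([C@@H]1[C@@H](OO)C=C(C)C(=O)C1)[C@H](CC=C(C)C)O[Si](C)(C)C(C)(C)C
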